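**Strategy.** The plan cuts the C1–C6 bond of the cyclohexene (C1 = C(OH)CH2OBz, C2 = CHOH, C3=C4, C5 and C6 = CHOAc). A SmI2 pinacol cyclisation of a (Z)-configured keto-aldehyde closes the ring and sets both carbinol centres, C1 quaternary, in one operation. It exploits the all-cis O–C2/O–C1/O–C6 triad: O2 and the C1 hydroxymethyl oxygen are held in a benzylidene 1,3-dioxan-5-one taken from D-glucose, so equatorial attack on that ketone fixes C1, the samarium bridge fixes C6 cis, and the C5 silyloxy group reinforces the same face. The precursor comes from one Z-selective Wittig union of two chiral-pool fragments.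

Key step: step 6

Remark: the ring atoms of the target are called C1–C6 as defined above throughout. Commercial 4,6-O-benzylidene-D-glucopyranose is taken as the (R)-acetal with equatorial phenyl; this centre is a spectator and is lost in step 8.

**Step 1**
Reactants: 1 (2R)-3-chloropropane-1,2-diol
Product: 2 [(2R)-2,3-dihydroxypropyl]triphenylphosphonium chloride
Conditions: PPh3, MeCN, sealed tube, 110 °C
Reagents that add atoms: triphenylphosphine, c1ccc(cc1)P(c1ccccc1)c1ccccc1
Why: SN2 quaternisation of the primary chloride by the phosphine (phosphonium salt formation) should proceed without touching the C2 stereocentre, which later becomes C5 of the target.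

**Step 2**
Reactants: 2 [(2R)-2,3-dihydroxypropyl]triphenylphosphonium chloride
Product: 3 [(2R)-2,3-bis(triethylsilyloxy)propyl]triphenylphosphonium chloride
Conditions: Et3SiCl, imidazole, CH2Cl2/DMF, 0 °C to rt
Reagents that add atoms: chlorotriethylsilane, CC[Si](Cl)(CC)CC
Why: Imidazole-mediated O-silylation should cap both hydroxyls, the weak base being unable to form the β-oxido betaine that would fragment.

**Step 3**
Reactants: 4 4,6-O-[(R)-benzylidene]-D-glucopyranose
Product: 6 (2R,4R,5R)-5-hydroxy-2-phenyl-1,3-dioxane-4-carbaldehyde, via formate ester 5 (not isolated)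
Conditions: NaIO4 (2.2 equiv), NaHCO3, H2O/THF, 0 °C to rt
Reagents that add atoms: none
Why: Malaprade glycol cleavage should cut C1–C2 and C2–C3 of the pyranose while the acetal blocks cleavage at C3–C4, the O5 formate hydrolysing in the buffered medium, so that glucose C4 and C5 are carried over unchanged as the dioxane stereocentres.

**Step 4**
Reactants: 3 [(2R)-2,3-bis(triethylsilyloxy)propyl]triphenylphosphonium chloride; 6 (2R,4R,5R)-5-hydroxy-2-phenyl-1,3-dioxane-4-carbaldehyde
Product: 8 (2R,4S,5R)-4-[(1Z,3S)-3,4-bis(triethylsilyloxy)but-1-en-1-yl]-2-phenyl-1,3-dioxan-5-ol, via phosphorus ylide 7 (not isolated)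
Conditions: 3 (2.3 equiv), KN(SiMe3)2 (2.2 equiv), THF, −78 °C; then 6, −78 to −20 °C
Reagents that add atoms: none
Why: Wittig olefination with a non-stabilised ylide under salt-free conditions should give the Z alkene through the kinetic cis-oxaphosphetane, the low temperature suppressing β-elimination of silanolate, the extra ylide covering the free hydroxyl, and the equatorial formyl-bearing centre being the stable epimer on the locked chair.

**Step 5**
Reactants: 8 (2R,4S,5R)-4-[(1Z,3S)-3,4-bis(triethylsilyloxy)but-1-en-1-yl]-2-phenyl-1,3-dioxan-5-ol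
Product: 9 (2R,4S,5R)-4-[(1Z,3S)-4-hydroxy-3-(triethylsilyloxy)but-1-en-1-yl]-2-phenyl-1,3-dioxan-5-ol
Conditions: HF·pyridine, pyridine, THF, 0 °C
Reagents that add atoms: none
Why: Chemoselective desilylation should remove the primary triethylsilyl ether well before the hindered secondary allylic one under buffered fluoride, which also spares the acetal.

**Step 6**
Reactants: 9 (2R,4S,5R)-4-[(1Z,3S)-4-hydroxy-3-(triethylsilyloxy)but-1-en-1-yl]-2-phenyl-1,3-dioxan-5-ol
Product: 11 (2R,4aR,5R,6S,8aS)-2-phenyl-6-(triethylsilyloxy)-4a,5,6,8a-tetrahydro-4H-benzo[d][1,3]dioxine-4a,5-diol, via keto-aldehyde 10 (not isolated)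
Conditions: (COCl)2, DMSO, THF, −78 °C; Et3N, −78 to −40 °C; then added to SmI2 (6 equiv), t-BuOH, THF, −78 to −20 °C, high dilution
Reagents that add atoms: none
Why: After Swern oxidation of both hydroxyls, SmI2 reduces the aldehyde to a ketyl bound to trivalent samarium, whose carbon adds to the samarium-coordinated ketone carbon, and a second electron plus t-BuOH deliver the diol. The closest known reaction type is the SmI2 pinacol carbocyclisation of sugar-derived 1,6-dicarbonyl compounds to cyclitols, run in one pot after Swern oxidation. The cyclohexene closes in a 6-exo-trig ketyl–carbonyl mode and ends up trans-fused to the chair dioxane. C1 is set by equatorial attack on the 1,3-dioxan-5-one, the usual bias of such ketones and the approach that leads from the equatorial side chain to the strain-free trans-fused bicycle; this puts the new hydroxyl axial and cis to O2. C6 is set by the samarium bridge between the two oxygens, which enforces a cis diol, and by the equatorial C5 triethylsilyloxy group, which the ketyl oxygen avoids, so both elements call for the same face. The step needs coupling without loss of the α-oxygen substituents: the ring C–O bonds of the dioxanone lie near the carbonyl plane and cannot align with the ketyl, and high dilution at low temperature favours closure over simple reduction or dimerisation.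

**Step 7**
Reactants: 11 (2R,4aR,5R,6S,8aS)-2-phenyl-6-(triethylsilyloxy)-4a,5,6,8a-tetrahydro-4H-benzo[d][1,3]dioxine-4a,5-diol
Product: 13 (2R,4aS,5R,6S,8aS)-4a-hydroxy-2-phenyl-4a,5,6,8a-tetrahydro-4H-benzo[d][1,3]dioxine-5,6-diyl diacetate, via triol 12 (not isolated)
Conditions: Bu4NF, THF, 0 °C; then Ac2O, Et3N, DMAP (cat.), 0 °C to rt
Reagents that add atoms: acetic anhydride, CC(=O)OC(C)=O
Why: Fluoride desilylation followed by DMAP-catalysed acetylation should esterify the two secondary hydroxyls (C5 and C6), the axial tertiary ring-fusion hydroxyl being too hindered to react under these conditions.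

**Step 8**
Reactants: 13 (2R,4aS,5R,6S,8aS)-4a-hydroxy-2-phenyl-4a,5,6,8a-tetrahydro-4H-benzo[d][1,3]dioxine-5,6-diyl diacetate
Product: 14 (1R,2S,5S,6S)-5,6-dihydroxy-6-(hydroxymethyl)cyclohex-3-ene-1,2-diyl diacetate
Conditions: AcOH/H2O (4:1), 45 °C
Reagents that add atoms: none
Why: Acid-catalysed acetal hydrolysis should free the C2 hydroxyl and the primary hydroxyl, acetates being stable to aqueous acetic acid and the non-basic medium disfavouring acyl migration.

**Step 9**
Reactants: 14 (1R,2S,5S,6S)-5,6-dihydroxy-6-(hydroxymethyl)cyclohex-3-ene-1,2-diyl diacetate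
Product: 15 [(1S,2S,5S,6R)-5,6-bis(acetyloxy)-1,2-dihydroxycyclohex-3-en-1-yl]methyl benzoate
Conditions: BzCl (1.1 equiv), pyridine, CH2Cl2, −40 to 0 °C
Reagents that add atoms: benzoyl chloride, O=C(Cl)c1ccccc1
Why: Site-selective acylation should take the primary hydroxyl, which reacts faster than the secondary C2 hydroxyl flanked by the quaternary carbon and than the tertiary C1 hydroxyl.

**Compound list**
1 | (2R)-3-chloropropane-1,2-diol | OC[C@@H](O)CCl | starting material
2 | [(2R)-2,3-dihydroxypropyl]triphenylphosphonium chloride | OC[C@@H](O)C[P+](c1ccccc1)(c1ccccc1)c1ccccc1.[Cl-] | intermediate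
3 | [(2R)-2,3-bis(triethylsilyloxy)propyl]triphenylphosphonium chloride | CC[Si](CC)(CC)OC[C@@H](O[Si](CC)(CC)CC)C[P+](c1ccccc1)(c1ccccc1)c1ccccc1.[Cl-] | intermediate
4 | 4,6-O-[(R)-benzylidene]-D-glucopyranose (anomeric mixture) | OC1[C@H](O)[C@@H](O)[C@@H]2O[C@H](c3ccccc3)OC[C@H]2O1 | starting material
5 | (2R,4R,5R)-4-formyl-2-phenyl-1,3-dioxan-5-yl formate | O=C[C@@H]1O[C@H](c2ccccc2)OC[C@H]1OC=O | intermediate
6 | (2R,4R,5R)-5-hydroxy-2-phenyl-1,3-dioxane-4-carbaldehyde (2,4-O-benzylidene-D-erythrose) | O=C[C@@H]1O[C@H](c2ccccc2)OC[C@H]1O | intermediate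
7 | [(2R)-2,3-bis(triethylsilyloxy)propylidene]triphenyl-λ5-phosphane | CC[Si](CC)(CC)OC[C@@H](O[Si](CC)(CC)CC)C=P(c1ccccc1)(c1ccccc1)c1ccccc1 | intermediate
8 | (2R,4S,5R)-4-[(1Z,3S)-3,4-bis(triethylsilyloxy)but-1-en-1-yl]-2-phenyl-1,3-dioxan-5-ol | CC[Si](CC)(CC)OC[C@@H](O[Si](CC)(CC)CC)/C=C\[C@@H]1O[C@H](c2ccccc2)OC[C@H]1O | intermediate
9 | (2R,4S,5R)-4-[(1Z,3S)-4-hydroxy-3-(triethylsilyloxy)but-1-en-1-yl]-2-phenyl-1,3-dioxan-5-ol | OC[C@@H](O[Si](CC)(CC)CC)/C=C\[C@@H]1O[C@H](c2ccccc2)OC[C@H]1O | intermediate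
10 | (2S,3Z)-4-[(2R,4S)-5-oxo-2-phenyl-1,3-dioxan-4-yl]-2-(triethylsilyloxy)but-3-enal | O=C[C@@H](O[Si](CC)(CC)CC)/C=C\[C@@H]1O[C@H](c2ccccc2)OCC1=O | intermediate
11 | (2R,4aR,5R,6S,8aS)-2-phenyl-6-(triethylsilyloxy)-4a,5,6,8a-tetrahydro-4H-benzo[d][1,3]dioxine-4a,5-diol | CC[Si](CC)(CC)O[C@H]1C=C[C@@H]2O[C@H](c3ccccc3)OC[C@@]2(O)[C@@H]1O | intermediate
12 | (2R,4aR,5R,6S,8aS)-2-phenyl-4a,5,6,8a-tetrahydro-4H-benzo[d][1,3]dioxine-4a,5,6-triol | O[C@H]1C=C[C@@H]2O[C@H](c3ccccc3)OC[C@@]2(O)[C@@H]1O | intermediate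
13 | (2R,4aS,5R,6S,8aS)-4a-hydroxy-2-phenyl-4a,5,6,8a-tetrahydro-4H-benzo[d][1,3]dioxine-5,6-diyl diacetate | CC(=O)O[C@H]1C=C[C@@H]2O[C@H](c3ccccc3)OC[C@@]2(O)[C@@H]1OC(C)=O | intermediate
14 | (1R,2S,5S,6S)-5,6-dihydroxy-6-(hydroxymethyl)cyclohex-3-ene-1,2-diyl diacetate | CC(=O)O[C@H]1C=C[C@H](O)[C@@](O)(CO)[C@@H]1OC(C)=O | intermediate
15 | [(1S,2S,5S,6R)-5,6-bis(acetyloxy)-1,2-dihydroxycyclohex-3-en-1-yl]methyl benzoate | CC(=O)O[C@H]1C=C[C@H](O)[C@@](O)(COC(=O)c2ccccc2)[C@@H]1OC(C)=O | target

**Count.** Total steps: 9. Longest linear sequence: 8 steps (steps 1, 2, 4, 5, 6, 7, 8, 9).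

**Steps most likely to fail**

Step 6. The ring closure may occur on the wrong face of the ketone, or the ketyl stage may lose an α-oxygen substituent by β-elimination or stop at simple reduction of the aldehyde. The fallback sets out from 10, here made from 9 with Dess–Martin periodinane/NaHCO3 and used crude. An intramolecular crossed benzoin reaction under carbene catalysis (2-(pentafluorophenyl)-6,7-dihydro-5H-pyrrolo[2,1-c][1,2,4]triazol-2-ium tetrafluoroborate, Et3N, toluene, rt) would join the same two carbons without a reductant and give the ring-fused α-ketol (2R,4aS,6S,8aS)-4a-hydroxy-2-phenyl-6-(triethylsilyloxy)-4a,8a-dihydro-4H-benzo[d][1,3]dioxin-5(6H)-one F1. NaBH4 (MeOH, −40 °C) should then deliver hydride axially, anti to the axial C1 hydroxyl, to give the equatorial C6 alcohol and so come back to the route at 11.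

Step 4. The ylide may lose triethylsilanolate by β-elimination before it meets the aldehyde, or the Z selectivity may erode. The fallback sets out from 6 and builds the Z alkene by alkyne semi-hydrogenation.
- Ohira–Bestmann homologation (dimethyl (1-diazo-2-oxopropyl)phosphonate, K2CO3, MeOH) would give the alkyne (2R,4S,5R)-4-ethynyl-2-phenyl-1,3-dioxan-5-ol F2.
- NaH and 4-methoxybenzyl chloride would give its ether (2R,4S,5R)-4-ethynyl-5-[(4-methoxyphenyl)methoxy]-2-phenyl-1,3-dioxane F3.
- Lithiation (n-BuLi, THF, −78 °C) and acylation with N-methoxy-2-[(4-methoxyphenyl)methoxy]-N-methylacetamide would give the ynone 1-[(4-methoxyphenyl)methoxy]-4-{(2R,4S,5R)-5-[(4-methoxyphenyl)methoxy]-2-phenyl-1,3-dioxan-4-yl}but-3-yn-2-one F4.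
- Noyori transfer hydrogenation (RuCl[(R,R)-TsDPEN](p-cymene), HCO2H/Et3N) should set the carbinol centre under catalyst control and give (2S)-1-[(4-methoxyphenyl)methoxy]-4-{(2R,4S,5R)-5-[(4-methoxyphenyl)methoxy]-2-phenyl-1,3-dioxan-4-yl}but-3-yn-2-ol F5. The (R,R) catalyst is the enantiomer predicted to give the S carbinol; this is to be confirmed.
- Et3SiCl/imidazole would give its triethylsilyl ether F6.
- Semi-hydrogenation over Pd/CaCO3 poisoned with Pb(OAc)2 and quinoline (Lindlar conditions) would give the Z alkene (2R,4S,5R)-5-[(4-methoxyphenyl)methoxy]-4-[(1Z,3S)-4-[(4-methoxyphenyl)methoxy]-3-(triethylsilyloxy)but-1-en-1-yl]-2-phenyl-1,3-dioxane F7.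
- DDQ (CH2Cl2/pH 7 buffer) would remove both 4-methoxybenzyl ethers and come back to the route at 9.

Step 5. Fluoride may also cleave the secondary silyl ether, or the silyl group may migrate to the freed primary oxygen. The fallback sets out from 8 and omits the deprotection. Swern oxidation in CH2Cl2, warmed to −40 °C before the amine is added, would oxidise the free secondary alcohol and convert the primary triethylsilyl ether directly into the aldehyde while the secondary silyl ether survives. After solvent exchange to THF the product is 10, where the fallback comes back to the route for the SmI2 stage of step 6.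

**Further compounds**
F1 | step 6 | (2R,4aS,6S,8aS)-4a-hydroxy-2-phenyl-6-(triethylsilyloxy)-4a,8a-dihydro-4H-benzo[d][1,3]dioxin-5(6H)-one | CC[Si](CC)(CC)O[C@H]1C=C[C@@H]2O[C@H](c3ccccc3)OC[C@@]2(O)C1=O
F2 | step 4 | (2R,4S,5R)-4-ethynyl-2-phenyl-1,3-dioxan-5-ol | C#C[C@@H]1O[C@H](c2ccccc2)OC[C@H]1O
F3 | step 4 | (2R,4S,5R)-4-ethynyl-5-[(4-methoxyphenyl)methoxy]-2-phenyl-1,3-dioxane | C#C[C@@H]1O[C@H](c2ccccc2)OC[C@H]1OCc1ccc(OC)cc1
F4 | step 4 | 1-[(4-methoxyphenyl)methoxy]-4-{(2R,4S,5R)-5-[(4-methoxyphenyl)methoxy]-2-phenyl-1,3-dioxan-4-yl}but-3-yn-2-one | COc1ccc(COCC(=O)C#C[C@@H]2O[C@H](c3ccccc3)OC[C@H]2OCc2ccc(OC)cc2)cc1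
F5 | step 4 | (2S)-1-[(4-methoxyphenyl)methoxy]-4-{(2R,4S,5R)-5-[(4-methoxyphenyl)methoxy]-2-phenyl-1,3-dioxan-4-yl}but-3-yn-2-ol | COc1ccc(COC[C@@H](O)C#C[C@@H]2O[C@H](c3ccccc3)OC[C@H]2OCc2ccc(OC)cc2)cc1
F6 | step 4 | triethylsilyl ether of F5, (2R,4S,5R)-5-[(4-methoxyphenyl)methoxy]-4-[(3S)-4-[(4-methoxyphenyl)methoxy]-3-(triethylsilyloxy)but-1-yn-1-yl]-2-phenyl-1,3-dioxane | COc1ccc(COC[C@@H](O[Si](CC)(CC)CC)C#C[C@@H]2O[C@H](c3ccccc3)OC[C@H]2OCc2ccc(OC)cc2)cc1
F7 | step 4 | (2R,4S,5R)-5-[(4-methoxyphenyl)methoxy]-4-[(1Z,3S)-4-[(4-methoxyphenyl)methoxy]-3-(triethylsilyloxy)but-1-en-1-yl]-2-phenyl-1,3-dioxane | COc1ccc(COC[C@@H](O[Si](CC)(CC)CC)/C=C\[C@@H]2O[C@H](c3ccccc3)OC[C@H]2OCc2ccc(OC)cc2)cc1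
F0 | step 5 | none | none
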